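**Plan**

- Numbering: ring methine C1, C2H2, C3=C4(Me), C5, C6, C7=C8(Me), C9, C10, C11=C12(Me), C13H2, C14H2; carbinol C15 (15S, 1R in the target).
- Retrosynthesis: after removal of a C15 silyl ether, the 14-membered ring is cut at C12–C13. The C13–C14 ethylene bridge between C1 and the methyl-bearing alkene carbon C12 is what a C1 vinyl group becomes on hydroboration, opposite an (E)-C12 alkenyl iodide.
- The open chain is cut at C1–C15 (allylboration of (E)-geranylacetone), C1=C14 (cross-metathesis that brings in the allylboron unit), C1–C2 (vinyl cuprate on an allylic bromide) and C9–C10 (but-2-ynyl anion on an 8-bromogeranyl ether). C12–I comes from hydrozirconation–iodination.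
- Forward: geraniol is grown linearly into the C2–C14 iodo-allylboron chain, joined to geranylacetone, silylated, cyclised (the only ring, closed last) and desilylated.
- Stereochemistry: C15 and C1 arise together in the closed chair of an (R)-3,3′-dibromo-BINOL-catalysed allylboration (Z reagent gives the syn pair, the diol selects the ketone Re face). The E alkenes come from geraniol, geranylacetone and syn-hydrozirconation and are carried unchanged.

Key step: step 13

Assumption: (R)-3,3′-dibromo-BINOL is taken to direct the allyl group to the Re face of a methyl ketone whose larger substituent is equatorial in the chair, by analogy with the sense accepted for acetophenone with this catalyst class; if the first run shows the opposite sense, the (S) diol is used and nothing else changes.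

**Route**

Step 1
Reactants: 1 geraniol
Product: 2 geranyl tert-butyldimethylsilyl ether
Conditions: TBSCl, imidazole, CH2Cl2, 0 °C to rt
Reagents that add atoms: tert-butyldimethylsilyl chloride CC(C)(C)[Si](C)(C)Cl
Why: Silyl ether formation masks the allylic alcohol against the organolithium and zirconium hydride reagents used later and makes the adjacent alkene (C3=C4 of the target) less prone to the allylic oxidation that follows.

Step 2
Reactants: 2 geranyl tert-butyldimethylsilyl ether
Product: 3 (2E,6E)-8-[(tert-butyldimethylsilyl)oxy]-2,6-dimethylocta-2,6-dien-1-ol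
Conditions: SeO2 (cat.), t-BuOOH, salicylic acid (cat.), CH2Cl2, 0 °C to rt
Reagents that add atoms: tert-butyl hydroperoxide CC(C)(C)OO; selenium dioxide O=[Se]=O
Why: Catalytic selenium dioxide allylic oxidation (ene reaction followed by a 2,3-sigmatropic shift) hydroxylates the E methyl group of the more electron-rich terminal alkene, so the future C9 is obtained as an E allylic alcohol.

Step 3
Reactants: 3 (2E,6E)-8-[(tert-butyldimethylsilyl)oxy]-2,6-dimethylocta-2,6-dien-1-ol
Product: 4 tert-butyl{[(2E,6E)-8-bromo-3,7-dimethylocta-2,6-dien-1-yl]oxy}dimethylsilane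
Conditions: CBr4, PPh3, CH2Cl2, 0 °C
Reagents that add atoms: carbon tetrabromide BrC(Br)(Br)Br
Why: Appel bromination turns the primary allylic alcohol into the bromide under neutral conditions, without allylic transposition and without loss of the silyl ether.

Step 4
Reactants: 4 tert-butyl{[(2E,6E)-8-bromo-3,7-dimethylocta-2,6-dien-1-yl]oxy}dimethylsilane; 5 2-butyne
Product: 7 tert-butyl{[(2E,6E)-3,7-dimethyldodeca-2,6-dien-10-yn-1-yl]oxy}dimethylsilane, via but-2-ynyllithium 6 (not isolated)
Conditions: 5 (excess), n-BuLi, TMEDA, THF, −78 to 0 °C; then 4, −78 °C to rt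
Reagents that add atoms: none
Why: Propargylic lithiation of 2-butyne and SN2 alkylation at the unhindered CH2 of the allylic bromide forms C9–C10 and installs the methyl-capped alkyne that holds C10–C12 and the C12 methyl group.

Step 5
Reactants: 7 tert-butyl{[(2E,6E)-3,7-dimethyldodeca-2,6-dien-10-yn-1-yl]oxy}dimethylsilane
Product: 9 tert-butyl{[(2E,6E,10E)-11-iodo-3,7-dimethyldodeca-2,6,10-trien-1-yl]oxy}dimethylsilane, via alkenylzirconocene chloride 8 (not isolated)
Conditions: Cp2Zr(H)Cl (2.5 equiv), THF, 50 °C; then I2, 0 °C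
Reagents that add atoms: iodine II
Why: Schwartz hydrozirconation adds H and Zr syn across the alkyne and, with excess reagent, equilibrates zirconium onto the less hindered methyl-bearing carbon, and iodinolysis with retention then gives the E 2-iodoalkene (C11=C12 with iodine on C12) while the trisubstituted alkenes and the silyl ether are left alone.

Step 6
Reactants: 9 tert-butyl{[(2E,6E,10E)-11-iodo-3,7-dimethyldodeca-2,6,10-trien-1-yl]oxy}dimethylsilane
Product: 10 (2E,6E,10E)-11-iodo-3,7-dimethyldodeca-2,6,10-trien-1-ol
Conditions: Bu4NF, THF, 0 °C to rt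
Reagents that add atoms: none
Why: Fluoride-mediated desilylation frees the allylic alcohol and does not affect the alkenyl iodide.

Step 7
Reactants: 10 (2E,6E,10E)-11-iodo-3,7-dimethyldodeca-2,6,10-trien-1-ol
Product: 11 (2E,6E,10E)-1-bromo-11-iodo-3,7-dimethyldodeca-2,6,10-triene
Conditions: CBr4, PPh3, CH2Cl2, 0 °C
Reagents that add atoms: carbon tetrabromide BrC(Br)(Br)Br
Why: A second Appel bromination activates C2 as a primary allylic bromide, which is carried forward without storage.

Step 8
Reactants: 11 (2E,6E,10E)-1-bromo-11-iodo-3,7-dimethyldodeca-2,6,10-triene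
Product: 12 (4E,8E,12E)-13-iodo-5,9-dimethyltetradeca-1,4,8,12-tetraene
Conditions: CH2=CHMgBr, CuI (10 mol %), THF, −30 to 0 °C
Reagents that add atoms: vinylmagnesium bromide C=C[Mg]Br
Why: Copper-catalysed Grignard allylic substitution takes place at the primary carbon of the γ,γ-disubstituted allyl bromide (attack at the fully substituted γ carbon is disfavoured), which forms C1–C2 with the C3=C4 geometry kept, and the alkenyl iodide should not react at this temperature.

Step 9
Reactants: 12 (4E,8E,12E)-13-iodo-5,9-dimethyltetradeca-1,4,8,12-tetraene; 13 allylboronic acid pinacol ester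
Product: 14 2-[(2Z,5E,9E,13E)-14-iodo-6,10-dimethylpentadeca-2,5,9,13-tetraen-1-yl]-4,4,5,5-tetramethyl-1,3,2-dioxaborolane
Conditions: 13 (3 equiv), Mo(NAd)(CHCMe2Ph)(NC4H4)(OHIPT) (5 mol %), C6H6, rt, reduced pressure
Reagents that add atoms: none
Why: Z-selective olefin cross-metathesis with a monoaryloxide pyrrolide molybdenum alkylidene (Ad = 1-adamantyl, HIPT = 2,6-bis(2,4,6-triisopropylphenyl)phenyl) engages only the monosubstituted alkene, and the large aryloxide pushes both metallacyclobutane substituents toward the small imido ligand so that the new C1=C14 bond is Z.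

Step 10
Reactants: 14 2-[(2Z,5E,9E,13E)-14-iodo-6,10-dimethylpentadeca-2,5,9,13-tetraen-1-yl]-4,4,5,5-tetramethyl-1,3,2-dioxaborolane
Product: 15 potassium trifluoro[(2Z,5E,9E,13E)-14-iodo-6,10-dimethylpentadeca-2,5,9,13-tetraen-1-yl]borate
Conditions: KHF2, MeOH/H2O, 0 °C to rt
Reagents that add atoms: potassium hydrogen difluoride [K+].[F-].F
Why: Conversion of the pinacol boronate into its trifluoroborate removes the pinacol, which would block ligand exchange with a diol catalyst, and keeps the Z geometry because tetracoordinate boron cannot undergo a 1,3-boron shift.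

Step 11
Reactants: 15 potassium trifluoro[(2Z,5E,9E,13E)-14-iodo-6,10-dimethylpentadeca-2,5,9,13-tetraen-1-yl]borate; 16 (E)-geranylacetone
Product: 18 (6E,10S,11S,13E,17E,21E)-11-ethenyl-22-iodo-2,6,10,14,18-pentamethyltricosa-2,6,13,17,21-pentaen-10-ol, via allylboronic acid 17 (not isolated)
Conditions: SiO2, H2O, EtOAc, rt; then 16 (2 equiv), (R)-3,3′-Br2-BINOL (20 mol %), t-BuOH, 3 Å MS, PhMe, 0 °C to rt
Reagents that add atoms: none
Why: Hydrolysis on wet silica liberates the Z allylboronic acid 17, which exchanges reversibly with the chiral diol and adds to the ketone through a closed chair transition state (chiral-diol-catalysed allylboration of a ketone) with the homogeranyl arm equatorial and the Z γ-substituent axial, so that the C15 hydroxyl and the C2 chain come out syn, while the (R)-diol-bound boron exposes the ketone Re face and so sets 10S (C15) and with it 11S (C1).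

Step 12
Reactants: 18 (6E,10S,11S,13E,17E,21E)-11-ethenyl-22-iodo-2,6,10,14,18-pentamethyltricosa-2,6,13,17,21-pentaen-10-ol
Product: 19 triethyl{[(6E,10S,11S,13E,17E,21E)-11-ethenyl-22-iodo-2,6,10,14,18-pentamethyltricosa-2,6,13,17,21-pentaen-10-yl]oxy}silane
Conditions: Et3SiOTf, 2,6-lutidine, CH2Cl2, −78 to 0 °C
Reagents that add atoms: triethylsilyl trifluoromethanesulfonate CC[Si](CC)(CC)OS(=O)(=O)C(F)(F)F
Why: Silyl triflate silylation caps the hindered tertiary alcohol so that it neither consumes 9-BBN nor, as a tertiary homoallylic alkoxide, undergoes palladium-mediated retro-allylation in the next step.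

Step 13
Reactants: 19 triethyl{[(6E,10S,11S,13E,17E,21E)-11-ethenyl-22-iodo-2,6,10,14,18-pentamethyltricosa-2,6,13,17,21-pentaen-10-yl]oxy}silane
Product: 21 colleterpenol triethylsilyl ether, via B-alkyl-9-BBN borane 20 (not isolated)
Conditions: 9-BBN (1.5 equiv), THF, 0 °C to rt; then slow addition to PdCl2(dppf) (20 mol %), AsPh3 (40 mol %), Cs2CO3, DMF/THF/H2O, 50 °C, final concentration about 1 mM
Reagents that add atoms: none
Why: The dialkylborane 9-BBN delivers boron to the terminal carbon C13 of the lone vinyl group (intermediate 20); aqueous Cs2CO3 then quaternises boron, zerovalent palladium undergoes oxidative addition at C12–I, the primary alkyl group migrates from boron to palladium and reductive elimination joins C12 to C13. The closest known reaction type is the one-pot 9-BBN hydroboration and intramolecular B-alkyl Suzuki–Miyaura macrocyclisation of a terminal alkene onto an alkenyl iodide, with AsPh3 added to speed transmetalation. The 14-membered carbocycle closes by sp3–sp2 reductive elimination from a 15-membered alkyl(alkenyl)palladium cycle, and slow addition to high dilution should keep this ahead of oligomer formation. No stereocentre is made: C15 and C1 are spectators (C1 only changes descriptor from S to R because ring closure reorders its substituents), and the C11=C12 geometry is kept because oxidative addition and reductive elimination both proceed with retention at the alkenyl carbon. The step depends on 9-BBN discriminating the vinyl group from the four trisubstituted alkenes and the iodine-bearing alkene, which follows from its bulk, and on the alkylborane surviving until coupling, which the silyl-capped C15 oxygen and a degassed basic medium support.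

Step 14
Reactants: 21 colleterpenol triethylsilyl ether
Product: 22 colleterpenol
Conditions: Bu4NF, THF, rt to 40 °C
Reagents that add atoms: none
Why: Fluoride-mediated cleavage of the tertiary triethylsilyl ether releases the carbinol without touching the four trisubstituted alkenes or the two stereocentres.

**Compound list**

1 | geraniol, (2E)-3,7-dimethylocta-2,6-dien-1-ol | CC(C)=CCC/C(C)=C/CO | starting material
2 | tert-butyl{[(2E)-3,7-dimethylocta-2,6-dien-1-yl]oxy}dimethylsilane | CC(C)=CCC/C(C)=C/CO[Si](C)(C)C(C)(C)C | intermediate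
3 | (2E,6E)-8-[(tert-butyldimethylsilyl)oxy]-2,6-dimethylocta-2,6-dien-1-ol | OC/C(C)=C/CC/C(C)=C/CO[Si](C)(C)C(C)(C)C | intermediate
4 | tert-butyl{[(2E,6E)-8-bromo-3,7-dimethylocta-2,6-dien-1-yl]oxy}dimethylsilane | BrC/C(C)=C/CC/C(C)=C/CO[Si](C)(C)C(C)(C)C | intermediate
5 | 2-butyne | CC#CC | starting material
6 | but-2-ynyllithium | [Li]CC#CC | intermediate
7 | tert-butyl{[(2E,6E)-3,7-dimethyldodeca-2,6-dien-10-yn-1-yl]oxy}dimethylsilane | CC#CCC/C(C)=C/CC/C(C)=C/CO[Si](C)(C)C(C)(C)C | intermediate
8 | chlorobis(cyclopentadienyl)[(2E,6E,10E)-12-(tert-butyldimethylsilyloxy)-6,10-dimethyldodeca-2,6,10-trien-2-yl]zirconium (H and Zr cis) | C/C(=C\CC/C(C)=C/CC/C(C)=C/CO[Si](C)(C)C(C)(C)C)[Zr](Cl)(C1C=CC=C1)C1C=CC=C1 | intermediate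
9 | tert-butyl{[(2E,6E,10E)-11-iodo-3,7-dimethyldodeca-2,6,10-trien-1-yl]oxy}dimethylsilane | C/C(I)=C\CC/C(C)=C/CC/C(C)=C/CO[Si](C)(C)C(C)(C)C | intermediate
10 | (2E,6E,10E)-11-iodo-3,7-dimethyldodeca-2,6,10-trien-1-ol | C/C(I)=C\CC/C(C)=C/CC/C(C)=C/CO | intermediate
11 | (2E,6E,10E)-1-bromo-11-iodo-3,7-dimethyldodeca-2,6,10-triene | C/C(I)=C\CC/C(C)=C/CC/C(C)=C/CBr | intermediate
12 | (4E,8E,12E)-13-iodo-5,9-dimethyltetradeca-1,4,8,12-tetraene | C/C(I)=C\CC/C(C)=C/CC/C(C)=C/CC=C | intermediate
13 | allylboronic acid pinacol ester, 2-allyl-4,4,5,5-tetramethyl-1,3,2-dioxaborolane | C=CCB1OC(C)(C)C(C)(C)O1 | starting material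
14 | 2-[(2Z,5E,9E,13E)-14-iodo-6,10-dimethylpentadeca-2,5,9,13-tetraen-1-yl]-4,4,5,5-tetramethyl-1,3,2-dioxaborolane | C/C(I)=C\CC/C(C)=C/CC/C(C)=C/C/C=C\CB1OC(C)(C)C(C)(C)O1 | intermediate
15 | potassium trifluoro[(2Z,5E,9E,13E)-14-iodo-6,10-dimethylpentadeca-2,5,9,13-tetraen-1-yl]borate | C/C(I)=C\CC/C(C)=C/CC/C(C)=C/C/C=C\C[B-](F)(F)F.[K+] | intermediate
16 | (E)-geranylacetone, (5E)-6,10-dimethylundeca-5,9-dien-2-one, bought as the single E isomer | CC(C)=CCC/C(C)=C/CCC(C)=O | starting material
17 | [(2Z,5E,9E,13E)-14-iodo-6,10-dimethylpentadeca-2,5,9,13-tetraen-1-yl]boronic acid | C/C(I)=C\CC/C(C)=C/CC/C(C)=C/C/C=C\CB(O)O | intermediate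
18 | (6E,10S,11S,13E,17E,21E)-11-ethenyl-22-iodo-2,6,10,14,18-pentamethyltricosa-2,6,13,17,21-pentaen-10-ol | CC(C)=CCC/C(C)=C/CC[C@](C)(O)[C@H](C=C)C/C=C(\C)CC/C=C(\C)CC/C=C(\C)I | intermediate
19 | triethyl{[(6E,10S,11S,13E,17E,21E)-11-ethenyl-22-iodo-2,6,10,14,18-pentamethyltricosa-2,6,13,17,21-pentaen-10-yl]oxy}silane | CC(C)=CCC/C(C)=C/CC[C@](C)(O[Si](CC)(CC)CC)[C@H](C=C)C/C=C(\C)CC/C=C(\C)CC/C=C(\C)I | intermediate
20 | 19 with the vinyl group converted into CH2CH2 bonded to the boron of 9-borabicyclo[3.3.1]nonane (boron on C13) | CC(C)=CCC/C(C)=C/CC[C@](C)(O[Si](CC)(CC)CC)[C@H](CCB1C2CCCC1CCC2)C/C=C(\C)CC/C=C(\C)CC/C=C(\C)I | intermediate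
21 | colleterpenol triethylsilyl ether, triethyl{[(2S,5E)-6,10-dimethyl-2-[(1R,3E,7E,11E)-4,8,12-trimethylcyclotetradeca-3,7,11-trien-1-yl]undeca-5,9-dien-2-yl]oxy}silane | CC(C)=CCC/C(C)=C/CC[C@](C)(O[Si](CC)(CC)CC)[C@H]1C/C=C(\C)CC/C=C(\C)CC/C=C(\C)CC1 | intermediate
22 | colleterpenol, (2S,5E)-6,10-dimethyl-2-[(1R,3E,7E,11E)-4,8,12-trimethylcyclotetradeca-3,7,11-trien-1-yl]undeca-5,9-dien-2-ol | CC(C)=CCC/C(C)=C/CC[C@](C)(O)[C@H]1C/C=C(\C)CC/C=C(\C)CC/C=C(\C)CC1 | target

**Step count**

Total: 14 steps. Longest linear sequence: 14 steps (1 to 22); 5, 13 and 16 enter as purchased reagents.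

**Steps most likely to fail**

Step 11. The diol-bound boron may discriminate poorly between the two ketone faces, the methyl and homogeranyl groups may compete for the equatorial site of the chair, and the free allylboronic acid may be lost by oxidation or protodeboronation. Fallback, setting out from 15 and 16 and returning at 18: catalyst control is given up in favour of resolution. Acid 17 is generated as before and added to 16 without diol (PhMe, rt), where the closed transition state should still give the syn pair, now as 18 together with its mirror image (6E,10R,11R,13E,17E,21E)-11-ethenyl-22-iodo-2,6,10,14,18-pentamethyltricosa-2,6,13,17,21-pentaen-10-ol F1. The two are separated by preparative chromatography on a cellulose tris(3,5-dimethylphenylcarbamate) stationary phase, and 18 goes on to step 12.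

Step 13. Intermolecular coupling may outrun ring closure, and the alkylborane may be lost by protodeboronation or the alkenylpalladium iodide by reduction before transmetalation. Fallback, setting out from 19 and returning at 21: the same C12–C13 bond is closed by an intramolecular Negishi coupling. Hydroboration of 19 with 9-BBN and oxidation (NaOH, H2O2, 0 °C) would give the primary alcohol, 19 with CH2CH2OH in place of the vinyl group, F2. Treatment with I2, PPh3 and imidazole would give the primary iodide F3. Zinc dust with LiCl in THF should insert only into the sp3 C–I bond, giving the alkylzinc iodide F4. Slow addition of F4 to Pd(PPh3)4 in THF/NMP at 50 °C under high dilution would then deliver 21.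

Step 9. The metathesis may stall on the skipped diene, lose Z selectivity through secondary isomerisation, or be diverted into homocoupling.

**Further compounds**

F1 | step 11 | (6E,10R,11R,13E,17E,21E)-11-ethenyl-22-iodo-2,6,10,14,18-pentamethyltricosa-2,6,13,17,21-pentaen-10-ol, the enantiomer of 18 | CC(C)=CCC/C(C)=C/CC[C@@](C)(O)[C@@H](C=C)C/C=C(\C)CC/C=C(\C)CC/C=C(\C)I
F2 | step 13 | primary alcohol, 19 with CH2CH2OH in place of the vinyl group | CC(C)=CCC/C(C)=C/CC[C@](C)(O[Si](CC)(CC)CC)[C@H](CCO)C/C=C(\C)CC/C=C(\C)CC/C=C(\C)I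
F3 | step 13 | primary iodide, 19 with CH2CH2I in place of the vinyl group | CC(C)=CCC/C(C)=C/CC[C@](C)(O[Si](CC)(CC)CC)[C@H](CCI)C/C=C(\C)CC/C=C(\C)CC/C=C(\C)I
F4 | step 13 | alkylzinc iodide, 19 with CH2CH2ZnI in place of the vinyl group | CC(C)=CCC/C(C)=C/CC[C@](C)(O[Si](CC)(CC)CC)[C@H](CC[Zn]I)C/C=C(\C)CC/C=C(\C)CC/C=C(\C)I
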